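(The earlier runs and the new flask are simulated on assumed constants, and the scatter is random.)

Take the target first, since the next run exists for it. After 10.0 min the north run holds 2.5 % of target against 16.2 % of solvolysis product, and the north-west run, with 11 equiv of second nucleophile instead of 7 equiv, holds 2.2 % against 14.7 %.

| flask | starting material | first nucleophile | second nucleophile | remark | time |
|---|---|---|---|---|---|
| north | 20 mM | 2.5 equiv (fed, over 8.0 min) | 7 equiv | run made earlier |  |
| north-west | 20 mM | 2.5 equiv (fed, over 8.0 min) | 11 equiv | run made earlier |  |
| south-east | 10 mM | 2.5 equiv (fed, over 8.0 min) | 5 equiv | run made earlier |  |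
| flask | 20 mM | 2.50 equiv (fed, over 8.0 min) | 5.00 equiv |  | 12 min |

- north (time / min: target / %, solvolysis product / %, starting material / %): 0.833: 0, 4.4, 52.1; 2.00: 0.7, 8.1, 31.1; 4.00: 0.3, 11.5, 16.7; 10.0: 2.5, 16.2, 5.7
- north-west (time / min: target / %, solvolysis product / %, starting material / %): 1.33: 0, 6.1, 39.6; 3.00: 0, 10.2, 21.2; 6.00: 1.0, 13.5, 10.5; 10.0: 2.2, 14.7, 6.1
- south-east (time / min: target / %, solvolysis product / %, starting material / %): 1.33: 0.2, 8.0, 55.2; 3.00: 0.5, 12.5, 34.1; 6.00: 0.7, 19.1, 17.7; 10.0: 1.5, 23.2, 10.3

(each reading ± 0.5 percentage points)

- what was read earlier has a scatter of 0.5 percentage points, one standard deviation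

- target present at 12 min, in percent of the starting material charged
- solvolysis product present at 12 min, in percent of the starting material charged
- starting material present at 12 min, in percent of the starting material charged
- concentration of first nucleophile at 12 min, in mM

Decide the charge of second nucleophile from those two runs. Their target differs by 0.3 percentage points, with a scatter of 0.5 points, so charge 5.00 equiv and keep the first nucleophile as it was. Do not freeze the concentration of first nucleophile, which climbs through the feed: the north run already held 11.5 % of solvolysis product at 4.00 min, half of the feed time. Freeze its course relative to the charge instead. The three earlier runs and this flask are each fed over 8.0 min, and the target had taken about 0.500 mM of the 50.0 mM charged by 10.0 min in the north run, so at a given time the concentration stands close to the same share of the charge.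

Define the capture ratio, a lumped selectivity factor, as target over solvolysis product, per mM of first nucleophile charged. Freeze also the sum of the two products, letting it stand from 10.0 min to 12 min although 5.7 % of starting material remained at the earlier time in the north run.

Charged first nucleophile: 50.0 mM

Capture ratio, north and north-west together: 0.00304 mM⁻¹

South-east alone, as a check: 0.00259 mM⁻¹

Sum of the two products: 17.8 %

My reckoning: target 2.35 %, solvolysis product 15.5 %, first nucleophile 49.5 mM.

The forecast differs a little, with 2.8 % of target, 15.8 % of solvolysis product, 4.5 % of starting material and 49 mM of first nucleophile. It opens: “The percentages do not close, so a large unseen loss is at work”.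

The flask gives 1.78 % of target, 16.1 % of solvolysis product, 4.32 % of starting material and 49.6 mM of first nucleophile.

    second nucleophile + intermediate → other capture product (k = 3.10 M⁻¹ s⁻¹)
    starting material → intermediate (k = 0.00140 s⁻¹)
    second nucleophile → decomposed reagent (k = 0.0100 s⁻¹)
    first nucleophile + intermediate → target (k = 36.0 M⁻¹ s⁻¹)
    intermediate → solvolysis product (k = 5.70 s⁻¹)
    2 starting material → homo dimer (k = 0.410 M⁻¹ s⁻¹)

Read the capture ratio from this flask: 0.00221 mM⁻¹, with the sum at 17.9 %. Now charge 10.0 equiv of first nucleophile, which is 200 mM. The ratio of target to solvolysis product becomes 0.442, so reckon 5.48 % of target and 12.4 % of solvolysis product. That neighbour gives 4.90 % of target, less than reckoned, and 13.0 % of solvolysis product, and their sum stands at 17.9 %.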